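**Retrosynthetic overview**

1. Lutein dimyristate 15 is opened at its two ester C–O bonds to lutein 13 and myristoyl chloride 14.
2. Lutein 13 is traced back to (6'R)-α-carotene 11 by removing both hydroxyl groups. The strategy rests on the fact that the C40 skeleton is a pure hydrocarbon whose only heteroatoms sit on C3 (an unactivated CH2 of ring β, between C2 and C4) and on C3' (the allylic CH2 of ring ε). A pair of cytochrome P450 ring hydroxylases installs both C–O bonds and both carbinol stereocentres.
3. α-Carotene 11 is cut at C11'=C12' (Wittig) into the α-C15 phosphonium salt 9 and the C25 aldehyde 6. Aldehyde 6 is cut at C11=C12 (Wittig) into the β-C15 salt 3 and the C10 dialdehyde 4.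
4. Salts 3 and 9 come from β-ionone 1 and (R)-α-ionone 7 by vinyl Grignard addition and PPh3·HBr. The C6' stereocentre is bought with 7.
5. No ring is formed in the route: ring β arrives with 1 and ring ε with 7.

Key step: step 7

Assumption: (R)-α-ionone 7 is taken as purchasable in high enantiomeric purity. All polyenes are handled under argon in dim light. The carbinol configuration in 2 and 8 is left undefined because that carbon becomes sp2 in the next step.

**Route**

Step 1
Reactants: 1 β-ionone
Product: 2 vinyl-β-ionol, (1E)-3-methyl-1-(2,6,6-trimethylcyclohex-1-en-1-yl)penta-1,4-dien-3-ol (racemic)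
Conditions: CH2=CHMgBr (1.3 equiv), THF, −20 to 0 °C; then sat. aq NH4Cl
Reagents that add atoms: vinylmagnesium bromide, C=C[Mg]Br
Why: Grignard 1,2-addition to the ketone of the dienone, the conjugate position C7 being shielded by the ring methyl groups; the new carbinol centre forms as a racemate and is erased in step 2.

Step 2
Reactants: 2 vinyl-β-ionol
Product: 3 β-C15 salt, [(2E,4E)-3-methyl-5-(2,6,6-trimethylcyclohex-1-en-1-yl)penta-2,4-dien-1-yl]triphenylphosphonium bromide
Conditions: PPh3·HBr (1.05 equiv), MeOH, 0 °C to rt; crystallisation
Reagents that add atoms: triphenylphosphonium bromide, [Br-].[PH+](c1ccccc1)(c1ccccc1)c1ccccc1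
Why: Acid-induced ionisation of the tertiary bis-allylic alcohol gives a pentadienyl cation that PPh3 captures at the unhindered terminus (SN1 substitution with allylic transposition), and the trisubstituted C9=C10 bond settles as the more stable E isomer.

Step 3
Reactants: 3 β-C15 salt; 4 (2E,4E,6E)-2,7-dimethylocta-2,4,6-trienedial
Product: 6 (all-E)-12'-apo-β-caroten-12'-al, via β-C15 ylide 5 (not isolated)
Conditions: 4 (2.5 equiv), NaOMe (1.0 equiv, slow addition), CH2Cl2/MeOH, −10 to 20 °C; then heptane, reflux (Z to E); chromatography, excess 4 recovered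
Reagents that add atoms: none
Why: Wittig olefination forms C11=C12, and mono-olefination should dominate because 4 is in excess and the surviving formyl group, now the terminus of a donor-rich polyene, is less electrophilic than those of 4; the strained 11Z isomer relaxes to all-E on heating.

Step 4
Reactants: 7 (R)-α-ionone
Product: 8 vinyl-α-ionol, (1E)-3-methyl-1-[(1R)-2,6,6-trimethylcyclohex-2-en-1-yl]penta-1,4-dien-3-ol (both carbinol epimers)
Conditions: CH2=CHMgBr (1.3 equiv), THF, −30 to 0 °C; then sat. aq NH4Cl
Reagents that add atoms: vinylmagnesium bromide, C=C[Mg]Br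
Why: Grignard 1,2-addition at low temperature outruns enolisation, so the doubly allylic C6–H and with it the (R) centre stay untouched; the new carbinol centre is erased in step 5.

Step 5
Reactants: 8 vinyl-α-ionol
Product: 9 α-C15 salt, [(2E,4E)-3-methyl-5-[(1R)-2,6,6-trimethylcyclohex-2-en-1-yl]penta-2,4-dien-1-yl]triphenylphosphonium bromide
Conditions: PPh3·HBr (1.0 equiv), CH2Cl2/MeOH, 0 °C, short reaction time; crystallisation
Reagents that add atoms: triphenylphosphonium bromide, [Br-].[PH+](c1ccccc1)(c1ccccc1)c1ccccc1
Why: Same SN1 substitution with allylic transposition as in step 2; with the phosphine present from the start and the mixture kept cold, capture of the pentadienyl cation at C11 should outrun proton loss from C6 and protonation of the isolated ring alkene, so the (R) centre and the ε-type double bond are kept.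

Step 6
Reactants: 9 α-C15 salt (1.1 equiv); 6 (all-E)-12'-apo-β-caroten-12'-al
Product: 11 (6'R)-α-carotene, (6'R)-β,ε-carotene, via α-C15 ylide 10 (not isolated)
Conditions: NaOMe (1.15 equiv), CH2Cl2/MeOH, 0 °C to rt, argon, dark; then heptane, reflux (Z to E); crystallisation
Reagents that add atoms: none
Why: Wittig olefination forms C11'=C12' and completes the C40 chain; methoxide is far too weak a base to remove the doubly allylic C6'–H, so the stereocentre is carried through, and heating converts the hindered 11'Z isomer into the all-E polyene.

Step 7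
Reactants: 11 (6'R)-α-carotene
Product: 13 lutein, (3R,3'R,6'R)-β,ε-carotene-3,3'-diol, via zeinoxanthin 12 (not isolated)
Conditions: lysate of E. coli co-expressing a β-ring and an ε-ring cytochrome P450 hydroxylase (transit peptides removed; the two enzymes are chosen by screening for 3R and 3'R, respectively), spinach ferredoxin, ferredoxin–NADP+ reductase, NADP+ (cat.), D-glucose, glucose dehydrogenase, catalase, 11 added in Tween 80 micelles, potassium phosphate buffer pH 7.5, air, 25 °C, dark; EtOAc/hexane extraction, chromatography
Reagents that add atoms: dioxygen, O=O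
Why: Each cytochrome P450 holds its ring over the heme, takes two electrons from NADPH through ferredoxin reductase and ferredoxin, and cleaves O2 to the tetravalent iron–oxo porphyrin radical cation, which abstracts one hydrogen atom from C3 (ring β) or C3' (ring ε) and returns hydroxyl to the carbon radical on the same face. The closest known reaction type is this same P450-catalysed ring 3-hydroxylation of α-carotene, the native substrate of such enzyme pairs, as it runs in plastids and in recombinant bacteria; supplying the substrate from outside on a preparative scale is the part that carries the risk. No ring is closed and two C–O bonds are formed, at C3 to give zeinoxanthin 12 and then at C3' to give 13. The new stereocentres C3 (R) and C3' (R) are set by the two active sites, each of which fixes its ring in one orientation so that only one of the two diastereotopic hydrogens faces the oxo ligand, and rebound with retention locks the configuration; the (6'R) centre brought in with 7 is the one the ε-ring pocket of the second enzyme has to accept. The step needs site selectivity for the unactivated C3 methylene of ring β over the allylic C4 methylene and the methyl groups, and for C3' over C2' and the polyene π bonds; this is secured by the fit of the natural hydrocarbon substrate, whose polyene fills the access channel and leaves only C3 or C3' within reach of the iron. No protecting group is needed because 11 carries nothing but C=C bonds, which the native reaction leaves untouched.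

Step 8
Reactants: 13 lutein; 14 myristoyl chloride (2.6 equiv)
Product: 15 lutein dimyristate, (3R,3'R,6'R)-β,ε-carotene-3,3'-diyl ditetradecanoate
Conditions: pyridine, DMAP (cat.), CH2Cl2, 0 °C to rt, argon, dark; MeOH quench; crystallisation
Reagents that add atoms: none
Why: DMAP-catalysed nucleophilic acyl substitution acylates both secondary hydroxyl groups at oxygen, so the C3 and C3' configurations are retained, and the pyridine base keeps the medium free of acid that would ionise the allylic C3'–O bond.

**Compound list**

1 | β-ionone | CC(=O)/C=C/C1=C(C)CCCC1(C)C | starting material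
2 | vinyl-β-ionol (racemic) | C=CC(C)(O)/C=C/C1=C(C)CCCC1(C)C | intermediate
3 | β-C15 triphenylphosphonium bromide | [Br-].CC1=C(/C=C/C(C)=C/C[P+](c2ccccc2)(c2ccccc2)c2ccccc2)C(C)(C)CCC1 | intermediate
4 | (2E,4E,6E)-2,7-dimethylocta-2,4,6-trienedial | O=C/C(C)=C/C=C/C=C(C)/C=O | starting material
5 | β-C15 ylide (triphenylphosphorane) | CC1=C(/C=C/C(C)=C/C=P(c2ccccc2)(c2ccccc2)c2ccccc2)C(C)(C)CCC1 | intermediate (not isolated)
6 | (all-E)-12'-apo-β-caroten-12'-al | CC1=C(/C=C/C(C)=C/C=C/C(C)=C/C=C/C=C(C)/C=O)C(C)(C)CCC1 | intermediate
7 | (R)-α-ionone | CC(=O)/C=C/[C@H]1C(C)=CCCC1(C)C | starting material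
8 | vinyl-α-ionol (6R, carbinol epimers) | C=CC(C)(O)/C=C/[C@H]1C(C)=CCCC1(C)C | intermediate
9 | α-C15 triphenylphosphonium bromide (R) | [Br-].c1ccccc1[P+](c1ccccc1)(c1ccccc1)C/C=C(C)/C=C/[C@H]2C(C)=CCCC2(C)C | intermediate
10 | α-C15 ylide (triphenylphosphorane, R) | c1ccccc1P(c1ccccc1)(c1ccccc1)=C/C=C(C)/C=C/[C@H]2C(C)=CCCC2(C)C | intermediate (not isolated)
11 | (6'R)-α-carotene, (6'R)-β,ε-carotene | C1CC(C)=C(/C=C/C(C)=C/C=C/C(C)=C/C=C/C=C(C)/C=C/C=C(C)/C=C/[C@H]2C(C)=CCCC2(C)C)C(C)(C)C1 | intermediate
12 | zeinoxanthin, (3R,6'R)-β,ε-caroten-3-ol | O[C@@H]1CC(C)=C(/C=C/C(C)=C/C=C/C(C)=C/C=C/C=C(C)/C=C/C=C(C)/C=C/[C@H]2C(C)=CCCC2(C)C)C(C)(C)C1 | intermediate (not isolated)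
13 | lutein, (3R,3'R,6'R)-β,ε-carotene-3,3'-diol | O[C@@H]1CC(C)=C(/C=C/C(C)=C/C=C/C(C)=C/C=C/C=C(C)/C=C/C=C(C)/C=C/[C@H]2C(C)=C[C@H](O)CC2(C)C)C(C)(C)C1 | intermediate
14 | myristoyl chloride (tetradecanoyl chloride) | CCCCCCCCCCCCCC(=O)Cl | starting material
15 | lutein dimyristate | CCCCCCCCCCCCCC(=O)O[C@@H]1CC(C)=C(/C=C/C(C)=C/C=C/C(C)=C/C=C/C=C(C)/C=C/C=C(C)/C=C/[C@H]2C(C)=C[C@H](OC(=O)CCCCCCCCCCCCC)CC2(C)C)C(C)(C)C1 | target

**Totals**

Total step count: 8.
Longest linear sequence: 6 steps (steps 1, 2, 3, 6, 7, 8, from β-ionone 1).

**Steps most likely to fail**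

Step 7. The water-insoluble carotene may not reach the two active sites from the micelles, turnover may stall after the first hydroxylation, and oxygen species from uncoupled turnover may bleach the polyene.
Fallback: the two C–H oxidations are separated and ring β is given to a different enzyme class. The fallback sets out from α-carotene 11 and returns at lutein 13.
- First stage: 11 is incubated with membranes of E. coli expressing a bacterial non-heme di-iron carotene 3-hydroxylase, whose identity is fixed by a screen for the 3R alcohol, with ferredoxin, ferredoxin–NADP+ reductase and the NADPH-regenerating system, under air. This enzyme is expected to oxidise only ring β and to stop at zeinoxanthin 12, which is isolated by chromatography.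
- Second stage: the mono-ol 12, which inserts into phosphatidylcholine liposomes more readily than the hydrocarbon, is given in liposomes to the chosen ε-ring P450 hydroxylase alone with the same electron supply, and should give 13.
- No compound outside the list is made (F0).

Step 5. The pentadienyl cation next to C6 may lose the C6 proton or shift hydride before it is captured, which would erase the stereocentre, and the ring double bond may migrate into conjugation.
Fallback: a cation-free chain extension that sets out from (R)-α-ionone 7 and returns at the α-C15 salt 9.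
- Horner–Wadsworth–Emmons reaction of 7 with triethyl phosphonoacetate (NaH, THF, 0 °C to rt) should give ethyl (2E,4E)-3-methyl-5-[(1R)-2,6,6-trimethylcyclohex-2-en-1-yl]penta-2,4-dienoate F1 after removal of the 2Z isomer.
- Reduction with (i-Bu)2AlH (CH2Cl2, −78 °C) should give the allylic alcohol (2E,4E)-3-methyl-5-[(1R)-2,6,6-trimethylcyclohex-2-en-1-yl]penta-2,4-dien-1-ol F2.
- Appel bromination (CBr4, PPh3, CH2Cl2, 0 °C) should give the primary allylic bromide (1R)-1-[(1E,3E)-5-bromo-3-methylpenta-1,3-dien-1-yl]-2,6,6-trimethylcyclohex-2-ene F3.
- Quaternisation of F3 with PPh3 (toluene, rt) should give 9.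

Step 3. The second formyl group of the symmetrical dialdehyde may also be olefinated, and the Z to E equilibration may stay incomplete.
Fallback: the dialdehyde is desymmetrised with a protecting group. The fallback sets out from dialdehyde 4 and returns at the C25 aldehyde 6.
- Acetalisation of 4 with one equivalent of 2,2-dimethylpropane-1,3-diol (pyridinium p-toluenesulfonate cat., CH2Cl2, molecular sieves, rt) should give the mono-acetal (2E,4E,6E)-7-(5,5-dimethyl-1,3-dioxan-2-yl)-2-methylocta-2,4,6-trienal F4. The first acetal makes the remaining conjugated formyl group less prone to acetalisation, and bis-acetal and unreacted 4 are recycled.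
- Wittig reaction of F4 with salt 3 (NaOMe, CH2Cl2/MeOH, via ylide 5) should give the C25 neopentyl glycol acetal, 12'-apo-β-caroten-12'-al 5,5-dimethyl-1,3-dioxane acetal F5.
- Hydrolysis of F5 with aqueous oxalic acid in acetone at rt should give 6.

**Further compounds**

F0 | step 7 | none | none
F1 | step 5 | ethyl (2E,4E)-3-methyl-5-[(1R)-2,6,6-trimethylcyclohex-2-en-1-yl]penta-2,4-dienoate | CCOC(=O)/C=C(C)/C=C/[C@H]1C(C)=CCCC1(C)C
F2 | step 5 | (2E,4E)-3-methyl-5-[(1R)-2,6,6-trimethylcyclohex-2-en-1-yl]penta-2,4-dien-1-ol | OC/C=C(C)/C=C/[C@H]1C(C)=CCCC1(C)C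
F3 | step 5 | (1R)-1-[(1E,3E)-5-bromo-3-methylpenta-1,3-dien-1-yl]-2,6,6-trimethylcyclohex-2-ene | BrC/C=C(C)/C=C/[C@H]1C(C)=CCCC1(C)C
F4 | step 3 | (2E,4E,6E)-7-(5,5-dimethyl-1,3-dioxan-2-yl)-2-methylocta-2,4,6-trienal | O=C/C(C)=C/C=C/C=C(C)/C1OCC(C)(C)CO1
F5 | step 3 | 12'-apo-β-caroten-12'-al 5,5-dimethyl-1,3-dioxane acetal | CC1=C(/C=C/C(C)=C/C=C/C(C)=C/C=C/C=C(C)/C2OCC(C)(C)CO2)C(C)(C)CCC1
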